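**Retrosynthetic overview**

- The free phenol and the methyl propanoate of the resorcinol-derived ring are unmasked last, by acid methanolysis of a saturated aryl lactone. That lactone is bought as 7-hydroxychroman-2-one and serves as the protecting group for both functions throughout.
- The coumarin C3–C4 double bond comes from DDQ dehydrogenation of a chroman-2-one. Its pyranone ring is closed by lactonisation of the C8a phenol onto an α-aryloxy ester (carried as the ethyl ester, whose alkoxy group is lost here).
- Key disconnection: on the coumarin benzene ring (C4a, C5, C6, C7, C8, C8a) the C6 methoxyl is para to the C8a oxygen and the C4 carbon chain sits on C4a, ortho to that oxygen. This 2-alkyl-4-methoxyphenol pattern is assembled by a Dötz benzannulation (bonds C5–C6, C4a–C8a, C8–C8a) from a 1-(methoxymethoxy)vinyl methoxycarbene chromium complex, a terminal alkyne and one CO ligand.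
- The carbene complex comes from α-lithiated methoxymethyl vinyl ether, Cr(CO)6 and MeOTf. The alkyne comes from Mitsunobu etherification of 7-hydroxychroman-2-one with ethyl 2-hydroxypent-4-ynoate (zinc Barbier propargylation of ethyl glyoxylate).
- Ring order: the resorcinol-derived arene and its lactone are bought; the coumarin benzene ring is formed in step 5, the pyranone ring in step 7 and aromatised in step 8.

Key step: step 5

Remark: the carbon that becomes C3 of the coumarin is carried as a racemic sp3 centre from the propargylation to the dehydrogenation, where it becomes sp2; the target has no stereocentre, so racemic intermediates are used.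

**Route**

Step 1
Reactants: 1 1-bromo-2-(methoxymethoxy)ethane
Product: 2 methoxymethyl vinyl ether
Conditions: powdered KOH, Bu4NHSO4 (cat.), neat, 80 → 120 °C, product distilled out as formed
Reagents that add atoms: none
Why: E2 dehydrobromination of a 2-bromoethyl ether under solid–liquid phase-transfer conditions is a standard entry to vinyl ethers, and the acetal is inert to base.

Step 2
Reactants: 2 methoxymethyl vinyl ether; 3 chromium hexacarbonyl Cr(CO)6
Product: 6 pentacarbonyl{methoxy[1-(methoxymethoxy)ethenyl]carbene}chromium, via 1-(methoxymethoxy)vinyllithium 4 (not isolated), via lithium acylchromate 5 (not isolated)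
Conditions: s-BuLi, THF, −78 °C; Cr(CO)6, −78 °C → rt; solvent exchange to CH2Cl2, MeOTf, 0 °C
Reagents that add atoms: methyl trifluoromethanesulfonate (MeOTf), COS(=O)(=O)C(F)(F)F
Why: Fischer carbene synthesis, in which the acetal oxygen assists α-lithiation of the vinyl ether, the vinyllithium adds to a carbonyl ligand of Cr(CO)6 and the anionic acylchromate oxygen should be methylated far faster than the acetal or the enol ether.

Step 3
Reactants: 7 ethyl glyoxylate; 8 propargyl bromide
Product: 10 ethyl 2-hydroxypent-4-ynoate (racemic), via allenylzinc bromide 9 (not isolated)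
Conditions: Zn dust, THF, 0 °C → rt; 1 M HCl work-up
Reagents that add atoms: none
Why: Barbier propargylation, in which zinc inserts into the C–Br bond and the allenylzinc adds to the aldehyde through a cyclic SE2′ transition state to give the homopropargylic alcohol, the new centre being formed racemic and removed later.

Step 4
Reactants: 10 ethyl 2-hydroxypent-4-ynoate (racemic); 11 7-hydroxychroman-2-one
Product: 12 ethyl 2-[(2-oxochroman-7-yl)oxy]pent-4-ynoate (racemic)
Conditions: PPh3, DIAD, THF, 0 °C → rt
Reagents that add atoms: none
Why: Mitsunobu etherification of a phenol with a secondary α-hydroxy ester (SN2 with inversion, of no consequence for racemic material) runs without free base, so the aryl lactone that masks the second phenol and the propanoic acid should stay closed.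

Step 5
Reactants: 6 pentacarbonyl{methoxy[1-(methoxymethoxy)ethenyl]carbene}chromium; 12 ethyl 2-[(2-oxochroman-7-yl)oxy]pent-4-ynoate (racemic)
Product: 15 ethyl 3-[2-hydroxy-5-methoxy-4-(methoxymethoxy)phenyl]-2-[(2-oxochroman-7-yl)oxy]propanoate (racemic), via chromium-bound dienylketene 13 (not isolated), via tricarbonylchromium phenol complex 14 (not isolated)
Conditions: THF (0.2 M), 50 °C, argon; then EtOAc, air, rt, filtration through silica
Reagents that add atoms: none
Why: Thermal loss of one CO from 6 opens a site for alkyne 12, which inserts into the Cr=C bond with its unsubstituted terminus bonding to the carbene carbon (C5–C6), and CO insertion then gives the chromium-bound dienylketene 13 (C4a–C8a). Electrocyclisation of 13 closes the ring through C8–C8a and enolisation gives the arene complex 14, from which air strips the Cr(CO)3 unit. The closest known reaction type is the Dötz benzannulation of alkenyl(methoxy)carbene chromium complexes with terminal alkynes to 4-methoxyphenols, which includes cyclic α-alkoxyalkenyl complexes; the acyclic 1-alkoxyvinyl complex is a new member of that class. The one ring is closed by a thermal six-electron electrocyclisation of the dienylketene, the overall event being a [3+2+1] assembly of the carbene carbon with its two vinyl carbons, the two alkyne carbons and one carbonyl ligand. No stereocentre is formed and the existing racemic centre is not touched. The step needs regioselective insertion, which the terminal alkyne secures because its substituted carbon is placed beside the CO-derived carbon, away from the carbene substituents, and it needs phenol formation over cyclisation without CO uptake, which an alkenyl chromium complex in THF at moderate temperature should favour.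

Step 6
Reactants: 15 ethyl 3-[2-hydroxy-5-methoxy-4-(methoxymethoxy)phenyl]-2-[(2-oxochroman-7-yl)oxy]propanoate (racemic)
Product: 16 ethyl 3-(2,4-dihydroxy-5-methoxyphenyl)-2-[(2-oxochroman-7-yl)oxy]propanoate (racemic)
Conditions: ZnBr2, n-PrSH, CH2Cl2, 0 °C → rt
Reagents that add atoms: none
Why: Lewis-acid-assisted acetal cleavage with thiol capture, in which the methoxymethyl cation is trapped as a monothioacetal so that no formaldehyde is released onto the electron-rich dihydroxyarene, while the ester, the lactone and the methyl ether should be untouched.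

Step 7
Reactants: 16 ethyl 3-(2,4-dihydroxy-5-methoxyphenyl)-2-[(2-oxochroman-7-yl)oxy]propanoate (racemic)
Product: 17 7-hydroxy-6-methoxy-3-[(2-oxochroman-7-yl)oxy]chroman-2-one (racemic)
Conditions: TsOH·H2O (cat.), toluene, reflux, 4 Å molecular sieves (Soxhlet)
Reagents that add atoms: none
Why: Acid-catalysed intramolecular transesterification (lactonisation), in which only the C8a hydroxyl is ortho to the side chain and can reach the ester in a six-membered ring, with removal of ethanol driving the closure.

Step 8
Reactants: 17 7-hydroxy-6-methoxy-3-[(2-oxochroman-7-yl)oxy]chroman-2-one (racemic)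
Product: 19 7-hydroxy-6-methoxy-3-[(2-oxochroman-7-yl)oxy]-2H-chromen-2-one, via para-quinone methide 18 (not isolated)
Conditions: DDQ (1.05 equiv), 1,4-dioxane, rt → 40 °C
Reagents that add atoms: none
Why: DDQ dehydrogenation, in which the free C7 phenol para to C4a lets DDQ remove hydride from C4 under mild conditions to give the para-quinone methide, which tautomerises by loss of the acidic C3 proton to the coumarin, while the other lactone ring, lacking a free para phenol, should stay saturated.

Step 9
Reactants: 19 7-hydroxy-6-methoxy-3-[(2-oxochroman-7-yl)oxy]-2H-chromen-2-one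
Product: 20 methyl 3-{2-hydroxy-4-[(7-hydroxy-6-methoxy-2-oxo-2H-chromen-3-yl)oxy]phenyl}propanoate (CNP0259806.0)
Conditions: H2SO4 (cat.), MeOH, reflux; NaHCO3 before concentration
Reagents that add atoms: methanol, CO
Why: Acid-catalysed methanolysis (transesterification) of the saturated aryl lactone should give the methyl ester and free the phenol, whereas the coumarin lactone, held closed by its cis double bond and conjugation, is not opened.

**Compound list**

1 | 1-bromo-2-(methoxymethoxy)ethane | COCOCCBr | starting material
2 | methoxymethyl vinyl ether | COCOC=C | intermediate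
3 | chromium hexacarbonyl Cr(CO)6 | O=C=[Cr](=C=O)(=C=O)(=C=O)(=C=O)=C=O | starting material
4 | 1-(methoxymethoxy)vinyllithium | [Li]C(=C)OCOC | intermediate
5 | lithium pentacarbonyl{[1-(methoxymethoxy)ethenyl](oxido)carbene}chromate (lithium acylchromate) | [Li+].[O-]C(C(=C)OCOC)=[Cr](=C=O)(=C=O)(=C=O)(=C=O)=C=O | intermediate
6 | pentacarbonyl{methoxy[1-(methoxymethoxy)ethenyl]carbene}chromium | COCOC(=C)C(OC)=[Cr](=C=O)(=C=O)(=C=O)(=C=O)=C=O | intermediate
7 | ethyl glyoxylate | CCOC(=O)C=O | starting material
8 | propargyl bromide (3-bromoprop-1-yne) | C#CCBr | starting material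
9 | allenylzinc bromide (propa-1,2-dienylzinc bromide) | C=C=C[Zn]Br | intermediate
10 | ethyl 2-hydroxypent-4-ynoate, racemic | CCOC(=O)C(O)CC#C | intermediate
11 | 7-hydroxychroman-2-one | O=C1CCc2ccc(O)cc2O1 | starting material
12 | ethyl 2-[(2-oxochroman-7-yl)oxy]pent-4-ynoate, racemic | CCOC(=O)C(CC#C)Oc1ccc2CCC(=O)Oc2c1 | intermediate
13 | dienylketene bound to a Cr(CO)3 unit (π-bound metal fragment written as a separate part) | CCOC(=O)C(CC(=C=O)/C=C(OC)\C(=C)OCOC)Oc1ccc2CCC(=O)Oc2c1.O=C=[Cr](=C=O)=C=O | intermediate
14 | tricarbonylchromium eta-6 complex of phenol 15 (π-bound metal fragment written as a separate part) | CCOC(=O)C(Cc1cc(OC)c(OCOC)cc1O)Oc1ccc2CCC(=O)Oc2c1.O=C=[Cr](=C=O)=C=O | intermediate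
15 | ethyl 3-[2-hydroxy-5-methoxy-4-(methoxymethoxy)phenyl]-2-[(2-oxochroman-7-yl)oxy]propanoate, racemic | CCOC(=O)C(Cc1cc(OC)c(OCOC)cc1O)Oc1ccc2CCC(=O)Oc2c1 | intermediate
16 | ethyl 3-(2,4-dihydroxy-5-methoxyphenyl)-2-[(2-oxochroman-7-yl)oxy]propanoate, racemic | CCOC(=O)C(Cc1cc(OC)c(O)cc1O)Oc1ccc2CCC(=O)Oc2c1 | intermediate
17 | 7-hydroxy-6-methoxy-3-[(2-oxochroman-7-yl)oxy]chroman-2-one, racemic | COc1cc2CC(Oc3ccc4CCC(=O)Oc4c3)C(=O)Oc2cc1O | intermediate
18 | para-quinone methide tautomer of 19 (C7 carbonyl, C4a=C4 double bond) | COC1=CC2=CC(Oc3ccc4CCC(=O)Oc4c3)C(=O)OC2=CC1=O | intermediate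
19 | 7-hydroxy-6-methoxy-3-[(2-oxochroman-7-yl)oxy]-2H-chromen-2-one | COc1cc2cc(Oc3ccc4CCC(=O)Oc4c3)c(=O)oc2cc1O | intermediate
20 | methyl 3-{2-hydroxy-4-[(7-hydroxy-6-methoxy-2-oxo-2H-chromen-3-yl)oxy]phenyl}propanoate | COC(=O)CCc1ccc(Oc2cc3cc(OC)c(O)cc3oc2=O)cc1O | target

**Step count**

Total steps: 9. Longest linear sequence: 7 steps (steps 1, 2, 5, 6, 7, 8, 9, or equally steps 3, 4, 5, 6, 7, 8, 9).

**Steps most likely to fail**

1. Step 5. After alkyne insertion the donor-substituted vinylcarbene may cyclise without taking up CO (cyclopentannulation or furan formation), or the electron-rich complex may decompose before it inserts, so that little phenol forms. The fallback gives up the benzannulation for a Perkin-type coumarin synthesis and sets out from 11. Mitsunobu etherification of 11 with tert-butyl glycolate (PPh3, DIAD, THF) would give tert-butyl 2-[(2-oxochroman-7-yl)oxy]acetate F1. TFA in CH2Cl2 would give 2-[(2-oxochroman-7-yl)oxy]acetic acid F2. Perkin condensation of F2 with commercial 2,4-dihydroxy-5-methoxybenzaldehyde (Ac2O, Et3N, 120 °C) should give 7-acetoxy-6-methoxy-3-[(2-oxochroman-7-yl)oxy]-2H-chromen-2-one F3. Methanolic H2SO4 as in step 9 would remove the acetate and open the saturated lactone, so the fallback comes back to the route at 20.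

2. Step 8. The electron-rich guaiacol ring may be over-oxidised to a quinone, or the quinone methide may be captured by a nucleophile instead of tautomerising. The fallback sets out from 17 and uses a selenoxide elimination. Silylation (TBSCl, imidazole, DMF) would give 7-(tert-butyldimethylsilyloxy)-6-methoxy-3-[(2-oxochroman-7-yl)oxy]chroman-2-one F4. Its C3–H, flanked by the lactone carbonyl and the aryloxy group, is the most acidic C–H, so LiN(SiMe3)2 (1 equiv, THF, −78 °C) followed by PhSeBr should give the 3-phenylselanyl lactone F5. H2O2 with pyridine in CH2Cl2 at 0 °C would give the selenoxide F6, which undergoes syn-elimination towards C4 to give 7-(tert-butyldimethylsilyloxy)-6-methoxy-3-[(2-oxochroman-7-yl)oxy]-2H-chromen-2-one F7. TBAF buffered with AcOH in THF would return the route to 19.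

3. Step 2. The hard methylating agent may attack the acetal or the enol ether, or the complex may be lost in the presence of lithium salts and on silica. The fallback sets out from acylchromate 5 (made from 2 and 3 as in step 2) and replaces O-alkylation by acylation and alcoholysis. Cation exchange with aqueous Me4NBr would give the isolable tetramethylammonium acylchromate F8. Pivaloyl chloride in CH2Cl2 at −40 °C would give pentacarbonyl{[1-(methoxymethoxy)ethenyl](pivaloyloxy)carbene}chromium F9. Methanol at −40 → 0 °C should exchange the acyloxy group for methoxy, coming back to the route at 6.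

**Further compounds**

F1 | step 5 | tert-butyl 2-[(2-oxochroman-7-yl)oxy]acetate | CC(C)(C)OC(=O)COc1ccc2CCC(=O)Oc2c1
F2 | step 5 | 2-[(2-oxochroman-7-yl)oxy]acetic acid | OC(=O)COc1ccc2CCC(=O)Oc2c1
F3 | step 5 | 7-acetoxy-6-methoxy-3-[(2-oxochroman-7-yl)oxy]-2H-chromen-2-one | COc1cc2cc(Oc3ccc4CCC(=O)Oc4c3)c(=O)oc2cc1OC(C)=O
F4 | step 8 | 7-(tert-butyldimethylsilyloxy)-6-methoxy-3-[(2-oxochroman-7-yl)oxy]chroman-2-one, racemic | COc1cc2CC(Oc3ccc4CCC(=O)Oc4c3)C(=O)Oc2cc1O[Si](C)(C)C(C)(C)C
F5 | step 8 | 7-(tert-butyldimethylsilyloxy)-6-methoxy-3-[(2-oxochroman-7-yl)oxy]-3-(phenylselanyl)chroman-2-one, racemic | COc1cc2CC([Se]c5ccccc5)(Oc3ccc4CCC(=O)Oc4c3)C(=O)Oc2cc1O[Si](C)(C)C(C)(C)C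
F6 | step 8 | selenoxide of F5 | COc1cc2CC([Se](=O)c5ccccc5)(Oc3ccc4CCC(=O)Oc4c3)C(=O)Oc2cc1O[Si](C)(C)C(C)(C)C
F7 | step 8 | 7-(tert-butyldimethylsilyloxy)-6-methoxy-3-[(2-oxochroman-7-yl)oxy]-2H-chromen-2-one | COc1cc2cc(Oc3ccc4CCC(=O)Oc4c3)c(=O)oc2cc1O[Si](C)(C)C(C)(C)C
F8 | step 2 | tetramethylammonium pentacarbonyl{[1-(methoxymethoxy)ethenyl](oxido)carbene}chromate | C[N+](C)(C)C.[O-]C(C(=C)OCOC)=[Cr](=C=O)(=C=O)(=C=O)(=C=O)=C=O
F9 | step 2 | pentacarbonyl{[1-(methoxymethoxy)ethenyl](pivaloyloxy)carbene}chromium | COCOC(=C)C(OC(=O)C(C)(C)C)=[Cr](=C=O)(=C=O)(=C=O)(=C=O)=C=O
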